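**Plan**
- Retrosynthesis: the C1–C(=O)Ph bond is cut first (acylation of an aryllithium at C1). Then three bonds of ring A are cut at once, C5–C6, C3–C4 and C1–C6, which unravels the benzene ring into a cyclobutenone (supplying C6, C3, C2, C1) and an ynol silyl ether (supplying C5, C4).
- Enabling feature: ring A carries three differently substituted oxygens (C2 OMe, C4 OH, C6 OH) alternating with carbon groups (C1 benzoyl, C3 and C5 prenyl). Each oxygen can therefore arrive on its own precursor atom: OMe on the cyclobutenone, OSi on the alkyne, the free OH from the ketene carbonyl. The one ring CH left is C1.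
- Forward order: a prenylated methoxyalkyne is turned into the cyclobutenone by dichloroketene cycloaddition and dechlorination, and an ester homologation gives the siloxyalkyne. The thermal benzannulation then closes ring A, the only ring that is built.
- Endgame: MOM protection, lithiation at C1 with benzoyl transfer, then removal of MOM and of the silyl group.
- Stereochemistry: the target is achiral and its alkenes carry no geometry, so nothing has to be set.

Key step: step 5

Remark: ester 9 and amide 19 are taken as purchasable. Intermediate 14 has a transient stereocentre, forms as a racemate and loses it on ring opening.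

**Step 1**
Reactants: 1 chloroacetaldehyde dimethyl acetal (2-chloro-1,1-dimethoxyethane); 2 prenyl bromide (1-bromo-3-methylbut-2-ene)
Product: 4 1-methoxy-5-methylhex-4-en-1-yne, via sodium methoxyacetylide 3 (not isolated)
Conditions: NaNH2 (3 equiv), liq. NH3, −33 °C; then 2, −33 °C; solid NH4Cl, pentane extraction
Reagents that add atoms: none
Why: Twofold elimination (HCl, then MeOH) and deprotonation turn the chloroacetal into the alkoxyacetylide, which is alkylated at the primary carbon of the allylic bromide (SN2 alkylation of an acetylide), and with exactly three equivalents of amide no free base is left to isomerise the skipped enyne.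

**Step 2**
Reactants: 4 1-methoxy-5-methylhex-4-en-1-yne; 5 trichloroacetyl chloride
Product: 7 4,4-dichloro-3-methoxy-2-(3-methylbut-2-en-1-yl)cyclobut-2-en-1-one, via dichloroketene 6 (not isolated)
Conditions: zinc–copper couple, Et2O/DME, slow addition of 5, 0 °C to rt
Reagents that add atoms: none
Why: Ketene–ynol ether [2+2] cycloaddition in which the nucleophilic carbon β to oxygen attacks the ketene carbonyl carbon, placing prenyl at C2 and OMe at C3, while the ynol ether reacts far faster than the trisubstituted alkene and DME ties up ZnCl2.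

**Step 3**
Reactants: 7 4,4-dichloro-3-methoxy-2-(3-methylbut-2-en-1-yl)cyclobut-2-en-1-one
Product: 8 3-methoxy-2-(3-methylbut-2-en-1-yl)cyclobut-2-en-1-one
Conditions: Zn dust, AcOH, TMEDA, MeOH, 0 °C to rt
Reagents that add atoms: none
Why: Zinc reduction of the two chlorines α to the carbonyl (reductive dechlorination of 4,4-dichlorocyclobutenones), with the amine buffer protecting the acid-labile vinylogous ester and MeOH as solvent excluding alkoxy exchange.

**Step 4**
Reactants: 9 ethyl 4-methylpent-3-enoate
Product: 12 triisopropyl[(5-methylhex-4-en-1-yn-1-yl)oxy]silane, via dibromoketone enolate 10 (not isolated), via lithium ynolate 11 (not isolated)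
Conditions: CH2Br2, lithium 2,2,6,6-tetramethylpiperidide (LiTMP), THF, −78 °C; add 9; n-BuLi, −78 °C to rt; then TIPSCl, −78 °C to rt
Reagents that add atoms: dibromomethane, BrCBr; triisopropylsilyl chloride, CC(C)[Si](Cl)(C(C)C)C(C)C
Why: Kowalski ester homologation, in which LiCHBr2 adds to the ester, the dibromo enolate undergoes bromine–lithium exchange and carbenoid rearrangement with migration of the prenyl CH2 to give the ynolate, and the bulky chlorosilane traps it on oxygen.

**Step 5**
Reactants: 8 3-methoxy-2-(3-methylbut-2-en-1-yl)cyclobut-2-en-1-one; 12 triisopropyl[(5-methylhex-4-en-1-yn-1-yl)oxy]silane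
Product: 17 5-methoxy-2,4-bis(3-methylbut-2-en-1-yl)-3-(triisopropylsilyloxy)phenol, via vinylketene 13 (not isolated), via vinylcyclobutenone 14 (not isolated), via dienylketene 15 (not isolated), via cyclohexadienone 16 (not isolated)
Conditions: 12 (slight excess), toluene, 110 °C, sealed tube, degassed
Reagents that add atoms: none
Why: Heating opens 8 by 4π electrocyclic ring opening to vinylketene 13, whose ketene C=C adds the electron-rich siloxyalkyne in a [2+2] cycloaddition to give 14; a second 4π opening gives dienylketene 15, 6π electrocyclisation gives 16, and tautomerisation gives phenol 17. The closest known reaction type is the Danheiser benzannulation of cyclobutenones with trialkylsiloxyalkynes to monosilylated resorcinols; because the 3-methoxy group makes 8 a vinylogous ester, the first opening may need the upper end of the usual temperature range. Ring A is closed by the 6π electrocyclisation of 15 (C1–C6), after C5–C6 and C3–C4 have been made in the [2+2] event. No stereocentre survives, and only the (E)-dienylketene with the ketene and methoxyvinyl groups cis can close, the other isomer returning through 14. The step needs regioselectivity in the [2+2] event, and the polarisation of 12 secures it: its carbon β to oxygen bonds to the electrophilic ketene carbonyl carbon, so the silyloxy carbon ends meta to the new hydroxyl and between the two prenyl groups. A slight excess of 12 should suppress acylation of 17 by unconsumed ketene.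

**Step 6**
Reactants: 17 5-methoxy-2,4-bis(3-methylbut-2-en-1-yl)-3-(triisopropylsilyloxy)phenol
Product: 18 [3-methoxy-5-(methoxymethoxy)-2,6-bis(3-methylbut-2-en-1-yl)phenoxy]triisopropylsilane
Conditions: MOMCl, i-Pr2NEt, CH2Cl2, 0 °C to rt
Reagents that add atoms: chloromethyl methyl ether, COCCl
Why: O-alkylation of the phenol with the chloromethyl ether under amine base installs an acetal ether that serves as ortho-directing group and leaves the silyl ether and both alkenes untouched.

**Step 7**
Reactants: 18 [3-methoxy-5-(methoxymethoxy)-2,6-bis(3-methylbut-2-en-1-yl)phenoxy]triisopropylsilane; 19 N-methoxy-N-methylbenzamide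
Product: 21 [2-methoxy-6-(methoxymethoxy)-3,5-bis(3-methylbut-2-en-1-yl)-4-(triisopropylsilyloxy)phenyl](phenyl)methanone, via aryllithium 20 (not isolated)
Conditions: n-BuLi, THF, −20 to 0 °C; then 19, −78 °C to rt; aq. NH4Cl
Reagents that add atoms: none
Why: Directed ortho-metalation at the only ring hydrogen, which lies between OMe and OMOM where cooperative coordination makes deprotonation fastest, followed by single addition to the Weinreb amide through a chelated tetrahedral adduct that releases the ketone on work-up.

**Step 8**
Reactants: 21 [2-methoxy-6-(methoxymethoxy)-3,5-bis(3-methylbut-2-en-1-yl)-4-(triisopropylsilyloxy)phenyl](phenyl)methanone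
Product: 22 [2-hydroxy-6-methoxy-3,5-bis(3-methylbut-2-en-1-yl)-4-(triisopropylsilyloxy)phenyl](phenyl)methanone
Conditions: HCl (aq., 2 M), MeOH, rt
Reagents that add atoms: none
Why: Acid-catalysed acetal exchange removes the MOM group, which is activated by the ortho carbonyl, under conditions mild enough for the prenyl groups and the hindered aryl silyl ether, and the freed phenol is tied up by hydrogen bonding to the ketone.

**Step 9**
Reactants: 22 [2-hydroxy-6-methoxy-3,5-bis(3-methylbut-2-en-1-yl)-4-(triisopropylsilyloxy)phenyl](phenyl)methanone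
Product: 23 [2,4-dihydroxy-6-methoxy-3,5-bis(3-methylbut-2-en-1-yl)phenyl](phenyl)methanone
Conditions: Bu4NF, AcOH, THF, 0 °C
Reagents that add atoms: none
Why: Fluoride-induced cleavage of the aryl Si–O bond, buffered with acetic acid so that the polyphenol is not held as a basic phenoxide.

**Compound list**
1 | chloroacetaldehyde dimethyl acetal | COC(CCl)OC | starting material
2 | prenyl bromide (1-bromo-3-methylbut-2-ene) | CC(C)=CCBr | starting material
3 | sodium methoxyacetylide | [Na+].[C-]#COC | intermediate
4 | 1-methoxy-5-methylhex-4-en-1-yne | COC#CCC=C(C)C | intermediate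
5 | trichloroacetyl chloride | O=C(Cl)C(Cl)(Cl)Cl | starting material
6 | dichloroketene | O=C=C(Cl)Cl | intermediate
7 | 4,4-dichloro-3-methoxy-2-(3-methylbut-2-en-1-yl)cyclobut-2-en-1-one | COC1=C(CC=C(C)C)C(=O)C1(Cl)Cl | intermediate
8 | 3-methoxy-2-(3-methylbut-2-en-1-yl)cyclobut-2-en-1-one | COC1=C(CC=C(C)C)C(=O)C1 | intermediate
9 | ethyl 4-methylpent-3-enoate | CCOC(=O)CC=C(C)C | starting material
10 | lithium 1,1-dibromo-5-methylhexa-1,4-dien-2-olate (enolate of 1,1-dibromo-5-methylhex-4-en-2-one) | [Li+].[O-]C(CC=C(C)C)=C(Br)Br | intermediate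
11 | lithium 5-methylhex-4-en-1-yn-1-olate | [Li+].[O-]C#CCC=C(C)C | intermediate
12 | triisopropyl[(5-methylhex-4-en-1-yn-1-yl)oxy]silane | CC(C)=CCC#CO[Si](C(C)C)(C(C)C)C(C)C | intermediate
13 | 3-methoxy-2-(3-methylbut-2-en-1-yl)buta-1,3-dien-1-one (vinylketene) | C=C(OC)C(CC=C(C)C)=C=O | intermediate
14 | 4-(1-methoxyethenyl)-2,4-bis(3-methylbut-2-en-1-yl)-3-(triisopropylsilyloxy)cyclobut-2-en-1-one (racemic) | C=C(OC)C1(CC=C(C)C)C(=O)C(CC=C(C)C)=C1O[Si](C(C)C)(C(C)C)C(C)C | intermediate
15 | (3E)-5-methoxy-2,4-bis(3-methylbut-2-en-1-yl)-3-(triisopropylsilyloxy)hexa-1,3,5-trien-1-one (dienylketene) | O=C=C(CC=C(C)C)/C(O[Si](C(C)C)(C(C)C)C(C)C)=C(CC=C(C)C)\C(OC)=C | intermediate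
16 | 5-methoxy-2,4-bis(3-methylbut-2-en-1-yl)-3-(triisopropylsilyloxy)cyclohexa-2,4-dien-1-one | O=C1CC(OC)=C(CC=C(C)C)C(O[Si](C(C)C)(C(C)C)C(C)C)=C1CC=C(C)C | intermediate
17 | 5-methoxy-2,4-bis(3-methylbut-2-en-1-yl)-3-(triisopropylsilyloxy)phenol | COc1cc(O)c(CC=C(C)C)c(O[Si](C(C)C)(C(C)C)C(C)C)c1CC=C(C)C | intermediate
18 | [3-methoxy-5-(methoxymethoxy)-2,6-bis(3-methylbut-2-en-1-yl)phenoxy]triisopropylsilane | COCOc1cc(OC)c(CC=C(C)C)c(O[Si](C(C)C)(C(C)C)C(C)C)c1CC=C(C)C | intermediate
19 | N-methoxy-N-methylbenzamide | CON(C)C(=O)c1ccccc1 | starting material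
20 | [2-methoxy-6-(methoxymethoxy)-3,5-bis(3-methylbut-2-en-1-yl)-4-(triisopropylsilyloxy)phenyl]lithium | [Li]c1c(OC)c(CC=C(C)C)c(O[Si](C(C)C)(C(C)C)C(C)C)c(CC=C(C)C)c1OCOC | intermediate
21 | [2-methoxy-6-(methoxymethoxy)-3,5-bis(3-methylbut-2-en-1-yl)-4-(triisopropylsilyloxy)phenyl](phenyl)methanone | COCOc1c(C(=O)c2ccccc2)c(OC)c(CC=C(C)C)c(O[Si](C(C)C)(C(C)C)C(C)C)c1CC=C(C)C | intermediate
22 | [2-hydroxy-6-methoxy-3,5-bis(3-methylbut-2-en-1-yl)-4-(triisopropylsilyloxy)phenyl](phenyl)methanone | COc1c(CC=C(C)C)c(O[Si](C(C)C)(C(C)C)C(C)C)c(CC=C(C)C)c(O)c1C(=O)c1ccccc1 | intermediate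
23 | [2,4-dihydroxy-6-methoxy-3,5-bis(3-methylbut-2-en-1-yl)phenyl](phenyl)methanone | COc1c(CC=C(C)C)c(O)c(CC=C(C)C)c(O)c1C(=O)c1ccccc1 | target

**Step count**
Total: 9 steps. Longest linear sequence: 8 steps (steps 1, 2, 3, 5, 6, 7, 8, 9); step 4 is a one-step branch.

**Steps most likely to fail**

Step 5. The donor-stabilised vinylogous ester 8 may resist electrocyclic opening at temperatures the siloxyalkyne tolerates, or the methoxy vinylketene may oligomerise faster than it is trapped. The fallback makes the same vinylketene without a cyclobutenone; it sets out from prenyl bromide 2 and returns to the route at vinylketene 13, and so at phenol 17. Alkylation of methyl acetoacetate with 2 (NaOMe, MeOH) would give methyl 2-acetyl-5-methylhex-4-enoate F1. Enol ether formation (HC(OMe)3, cat. TsOH, MeOH) would give methyl (2E)-3-methoxy-2-(3-methylbut-2-en-1-yl)but-2-enoate F2; either alkene geometry serves. Saponification (LiOH, THF/H2O, cold acidification to pH 4) would give (2E)-3-methoxy-2-(3-methylbut-2-en-1-yl)but-2-enoic acid F3. Oxalyl chloride with cat. DMF in CH2Cl2 would give (2E)-3-methoxy-2-(3-methylbut-2-en-1-yl)but-2-enoyl chloride F4. Slow addition of F4 to Et3N and 12 in toluene would form 13 by vinylogous dehydrochlorination near room temperature, with the cycloadduct 14 rearranging to 17 on warming to 80 °C.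

Step 7. Deprotonation at the benzylic and allylic CH2 of a prenyl group may compete with ring metalation, or acyl transfer to the di-ortho-substituted aryllithium may be slow. The fallback avoids organolithium chemistry; it sets out from phenol 17 and returns at ketone 22, bypassing steps 6 to 8. Benzoylation of 17 (BzCl, Et3N, DMAP, CH2Cl2) would give 5-methoxy-2,4-bis(3-methylbut-2-en-1-yl)-3-(triisopropylsilyloxy)phenyl benzoate F5. Irradiation (254 nm, degassed cyclohexane) would bring about a photo-Fries 1,3-acyl shift to the only free ortho position. The product 22 is an ortho-hydroxybenzophenone, which sheds excitation by intramolecular proton transfer and should not react on with the alkenes.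

Step 4. The β,γ-unsaturated ester may be enolised at its doubly activated α-CH2 by LiCHBr2 or the amide base instead of undergoing carbonyl addition. The fallback reaches the ynolate by oxidation of an acetylide; it sets out from prenyl bromide 2 and returns at ynolate 11, and so at 12. Coupling of 2 with ethynylmagnesium bromide (cat. CuCl, THF) would give 5-methylhex-4-en-1-yne F6. Deprotonation with LiN(SiMe3)2 and oxidation of the lithium acetylide with lithium tert-butyl peroxide (from t-BuOOH and LiN(SiMe3)2, THF, −78 to 0 °C) would give 11, which is silylated with TIPSCl as in step 4.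

**Further compounds**
F1 | step 5 | methyl 2-acetyl-5-methylhex-4-enoate (racemic) | COC(=O)C(CC=C(C)C)C(C)=O
F2 | step 5 | methyl (2E)-3-methoxy-2-(3-methylbut-2-en-1-yl)but-2-enoate | CO/C(C)=C(\CC=C(C)C)C(=O)OC
F3 | step 5 | (2E)-3-methoxy-2-(3-methylbut-2-en-1-yl)but-2-enoic acid | CO/C(C)=C(\CC=C(C)C)C(=O)O
F4 | step 5 | (2E)-3-methoxy-2-(3-methylbut-2-en-1-yl)but-2-enoyl chloride | CO/C(C)=C(\CC=C(C)C)C(=O)Cl
F5 | step 7 | 5-methoxy-2,4-bis(3-methylbut-2-en-1-yl)-3-(triisopropylsilyloxy)phenyl benzoate | COc1cc(OC(=O)c2ccccc2)c(CC=C(C)C)c(O[Si](C(C)C)(C(C)C)C(C)C)c1CC=C(C)C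
F6 | step 4 | 5-methylhex-4-en-1-yne | C#CCC=C(C)C
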